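Everything rests on opening the oxolane (O1, C2, C3 carrying carbinol carbon C7, C4 carrying the arylmethyl group, C5) at O1–C2. C2 is the ring methylene β to benzylic C7, so the C2–C3–C7 array is folded into a 1-arylcyclopropanol, assembled convergently from a syringate ester and an enantiopure homoallylic alcohol by Kulinkovich hydroxycyclopropanation. Strain-driven, palladium-catalysed cleavage of the cyclopropanol C7–C2 bond then unmasks C2 as the electrophilic methylene of an aryl enone, which the primary hydroxyl oxygen O1 captures in the same flask; one operation closes the oxolane, sets the trans C3/C4 relationship and leaves a C7 ketone for reagent-controlled reduction. The key-step precursor is an acyclic cyclopropanol diol.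

Key step: step 8

Remark: cyclopropanol 12 is expected as a mixture of cyclopropane diastereomers; both cyclopropane stereocentres are erased or equilibrated in step 8, so only the side-chain centre (future C4) is specified for 12.

Step 1
Reactants: 1 methyl 4-hydroxy-3,5-dimethoxybenzoate (methyl syringate)
Product: 2 methyl 4-(benzyloxy)-3,5-dimethoxybenzoate
Conditions: BnBr, K2CO3, DMF, 60 °C
Reagents that add atoms: benzyl bromide, BrCc1ccccc1
Why: Williamson etherification of the hindered but acidic phenoxide with a reactive benzylic bromide should protect the phenol for all later organometallic steps.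

Step 2
Reactants: 2 methyl 4-(benzyloxy)-3,5-dimethoxybenzoate (part of the batch)
Product: 3 [4-(benzyloxy)-3,5-dimethoxyphenyl]methanol
Conditions: LiAlH4, THF, 0 °C
Reagents that add atoms: none
Why: Hydride reduction of the aryl ester to the benzylic alcohol should leave the benzyl and methyl ethers untouched.

Step 3
Reactants: 3 [4-(benzyloxy)-3,5-dimethoxyphenyl]methanol
Product: 4 2-(benzyloxy)-5-(bromomethyl)-1,3-dimethoxybenzene
Conditions: PBr3, CH2Cl2, 0 °C
Reagents that add atoms: phosphorus tribromide, BrP(Br)Br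
Why: Bromination of an electron-rich benzylic alcohol through its phosphite ester should be fast at low temperature, and the bromide is used directly.

Step 4
Reactants: 5 (4R)-4-benzyl-1,3-oxazolidin-2-one; 6 (E)-but-2-enoyl chloride
Product: 8 (4R)-4-benzyl-3-[(2E)-but-2-enoyl]-1,3-oxazolidin-2-one, via lithium oxazolidinide 7 (not isolated)
Conditions: n-BuLi, THF, −78 °C; then 6, −78 to 0 °C
Reagents that add atoms: none
Why: N-Acylation of the lithiated auxiliary with the acid chloride is the standard entry to the crotonyl imide.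

Step 5
Reactants: 8 (4R)-4-benzyl-3-[(2E)-but-2-enoyl]-1,3-oxazolidin-2-one; 4 2-(benzyloxy)-5-(bromomethyl)-1,3-dimethoxybenzene
Product: 10 (4R)-4-benzyl-3-[(2R)-2-{[4-(benzyloxy)-3,5-dimethoxyphenyl]methyl}but-3-enoyl]-1,3-oxazolidin-2-one, via sodium dienolate 9 (not isolated)
Conditions: NaN(SiMe3)2, THF, −78 °C; then 4, −78 to −40 °C
Reagents that add atoms: none
Why: Deconjugative Evans-type alkylation, in which γ-deprotonation gives the chelated (Z)-dienolate and the benzylic bromide attacks the α-carbon on the face opposite the auxiliary benzyl group, should set the (2R) centre that becomes C4.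

Step 6
Reactants: 10 (4R)-4-benzyl-3-[(2R)-2-{[4-(benzyloxy)-3,5-dimethoxyphenyl]methyl}but-3-enoyl]-1,3-oxazolidin-2-one
Product: 11 (2R)-2-{[4-(benzyloxy)-3,5-dimethoxyphenyl]methyl}but-3-en-1-ol
Conditions: LiBH4, MeOH (1 equiv), Et2O, 0 °C
Reagents that add atoms: none
Why: Reductive cleavage of the imide by LiBH4 should release the primary alcohol and the recoverable auxiliary without epimerising the α-vinyl centre or touching the alkene.

Step 7
Reactants: 11 (2R)-2-{[4-(benzyloxy)-3,5-dimethoxyphenyl]methyl}but-3-en-1-ol; 2 methyl 4-(benzyloxy)-3,5-dimethoxybenzoate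
Product: 12 1-[4-(benzyloxy)-3,5-dimethoxyphenyl]-2-[(2R)-1-[4-(benzyloxy)-3,5-dimethoxyphenyl]-3-hydroxypropan-2-yl]cyclopropan-1-ol (mixture of cyclopropane diastereomers)
Conditions: Ti(OiPr)4, c-C6H11MgCl (slow addition), THF, 20 °C
Reagents that add atoms: none
Why: Kulinkovich hydroxycyclopropanation with olefin exchange, in which the titanacyclopropane from Ti(OiPr)4 and c-C6H11MgCl trades cyclohexene for the alkene of the titanium-bound homoallylic alkoxide of 11 and then adds twice to the ester carbonyl of 2, should join both halves; the cyclopropane stereocentres need no control.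

Step 8
Reactants: 12 1-[4-(benzyloxy)-3,5-dimethoxyphenyl]-2-[(2R)-1-[4-(benzyloxy)-3,5-dimethoxyphenyl]-3-hydroxypropan-2-yl]cyclopropan-1-ol
Product: 14 [4-(benzyloxy)-3,5-dimethoxyphenyl][(3R,4R)-4-{[4-(benzyloxy)-3,5-dimethoxyphenyl]methyl}oxolan-3-yl]methanone, via hydroxy enone 13 (not isolated)
Conditions: Pd(OAc)2 (10 mol %), O2 (1 atm), DMSO, 30 °C; then DBU (0.3 equiv), 25 °C
Reagents that add atoms: none
Why: Palladium diacetate should bind the tertiary cyclopropanol as a divalent palladium alkoxide, strain-releasing β-carbon elimination should cleave the less substituted C7–C2 bond to a primary C2–palladium homoenolate, and β-hydride elimination from C3 should give hydroxy enone 13 while O2 reoxidises the palladium hydride; DBU then promotes conjugate addition of O1 to the exocyclic methylene C2 and equilibrates C3. The closest known reaction types are the palladium-catalysed aerobic opening of 2-substituted cyclopropanols to α-methylene ketones, its tandem use with hetero-Michael addition, and base-mediated 5-endo-trig oxa-Michael closures of hydroxy-tethered vinyl sulfones and acrylates. The oxolane closes in a 5-endo-trig mode, formally disfavoured but expected to be workable because the acceptor carbon is an unhindered terminal methylene, the addition is reversible, and the competing 5-exo hemiketal is non-productive and reverts. The new C3 stereocentre is set under thermodynamic control by the fixed C4 arylmethyl group, enolisation of the aryl ketone funnelling material into the trans (3R,4R) isomer. The step needs cleavage of the cyclopropanol CH2 bond and not the CH bond, secured by the organometallic rather than radical mechanism; it needs chemoselectivity for the strained tertiary alkoxide over the primary alcohol, secured by the low temperature; and it needs retention of C4, secured by ring closure outpacing isomerisation of the enone into conjugation with C4.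

Step 9
Reactants: 14 [4-(benzyloxy)-3,5-dimethoxyphenyl][(3R,4R)-4-{[4-(benzyloxy)-3,5-dimethoxyphenyl]methyl}oxolan-3-yl]methanone
Product: 15 (S)-[4-(benzyloxy)-3,5-dimethoxyphenyl][(3R,4R)-4-{[4-(benzyloxy)-3,5-dimethoxyphenyl]methyl}oxolan-3-yl]methanol
Conditions: (R)-2-methyl-CBS-oxazaborolidine (20 mol %), BH3·SMe2, THF, −20 °C
Reagents that add atoms: none
Why: Corey–Bakshi–Shibata reduction with the (R)-catalyst should deliver hydride to the aryl ketone face that gives the (S)-carbinol, and this sense is expected to be reinforced by the Felkin–Anh preference of the C3 centre (C4 as the large group, hydride anti to it).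

Step 10
Reactants: 15 (S)-[4-(benzyloxy)-3,5-dimethoxyphenyl][(3R,4R)-4-{[4-(benzyloxy)-3,5-dimethoxyphenyl]methyl}oxolan-3-yl]methanol
Product: 16 4-{(S)-hydroxy[(3R,4R)-4-(4-hydroxy-3,5-dimethoxybenzyl)oxolan-3-yl]methyl}-2,6-dimethoxyphenol (target)
Conditions: H2 (1 atm), Pd/C, EtOAc, 20 °C
Reagents that add atoms: none
Why: Hydrogenolysis of the two aryl benzyl ethers under neutral conditions should be much faster than cleavage of the secondary benzylic alcohol, and no stereocentre is affected.

Compound list
1 | methyl 4-hydroxy-3,5-dimethoxybenzoate (methyl syringate) | COC(=O)c1cc(OC)c(O)c(OC)c1 | starting material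
2 | methyl 4-(benzyloxy)-3,5-dimethoxybenzoate | COC(=O)c1cc(OC)c(OCc2ccccc2)c(OC)c1 | intermediate
3 | [4-(benzyloxy)-3,5-dimethoxyphenyl]methanol | OCc1cc(OC)c(OCc2ccccc2)c(OC)c1 | intermediate
4 | 2-(benzyloxy)-5-(bromomethyl)-1,3-dimethoxybenzene | BrCc1cc(OC)c(OCc2ccccc2)c(OC)c1 | intermediate
5 | (4R)-4-benzyl-1,3-oxazolidin-2-one | O=C1N[C@H](Cc2ccccc2)CO1 | starting material
6 | (E)-but-2-enoyl chloride | C/C=C/C(Cl)=O | starting material
7 | lithium salt of (4R)-4-benzyl-1,3-oxazolidin-2-one | [Li+].O=C1[N-][C@H](Cc2ccccc2)CO1 | intermediate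
8 | (4R)-4-benzyl-3-[(2E)-but-2-enoyl]-1,3-oxazolidin-2-one | C/C=C/C(=O)N1[C@H](Cc2ccccc2)COC1=O | intermediate
9 | sodium (Z)-dienolate of 8 | [Na+].C=C/C=C(\[O-])N1[C@H](Cc2ccccc2)COC1=O | intermediate
10 | (4R)-4-benzyl-3-[(2R)-2-{[4-(benzyloxy)-3,5-dimethoxyphenyl]methyl}but-3-enoyl]-1,3-oxazolidin-2-one | C=C[C@@H](Cc1cc(OC)c(OCc2ccccc2)c(OC)c1)C(=O)N1[C@H](Cc2ccccc2)COC1=O | intermediate
11 | (2R)-2-{[4-(benzyloxy)-3,5-dimethoxyphenyl]methyl}but-3-en-1-ol | C=C[C@@H](Cc1cc(OC)c(OCc2ccccc2)c(OC)c1)CO | intermediate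
12 | 1-[4-(benzyloxy)-3,5-dimethoxyphenyl]-2-[(2R)-1-[4-(benzyloxy)-3,5-dimethoxyphenyl]-3-hydroxypropan-2-yl]cyclopropan-1-ol | OC[C@H](Cc1cc(OC)c(OCc2ccccc2)c(OC)c1)C1CC1(O)c1cc(OC)c(OCc2ccccc2)c(OC)c1 | intermediate
13 | (3R)-1-[4-(benzyloxy)-3,5-dimethoxyphenyl]-3-{[4-(benzyloxy)-3,5-dimethoxyphenyl]methyl}-4-hydroxy-2-methylidenebutan-1-one | OC[C@H](Cc1cc(OC)c(OCc2ccccc2)c(OC)c1)C(=C)C(=O)c1cc(OC)c(OCc2ccccc2)c(OC)c1 | intermediate
14 | [4-(benzyloxy)-3,5-dimethoxyphenyl][(3R,4R)-4-{[4-(benzyloxy)-3,5-dimethoxyphenyl]methyl}oxolan-3-yl]methanone | COc1cc(C[C@H]2COC[C@@H]2C(=O)c2cc(OC)c(OCc3ccccc3)c(OC)c2)cc(OC)c1OCc1ccccc1 | intermediate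
15 | (S)-[4-(benzyloxy)-3,5-dimethoxyphenyl][(3R,4R)-4-{[4-(benzyloxy)-3,5-dimethoxyphenyl]methyl}oxolan-3-yl]methanol | COc1cc(C[C@H]2COC[C@@H]2[C@H](O)c2cc(OC)c(OCc3ccccc3)c(OC)c2)cc(OC)c1OCc1ccccc1 | intermediate
16 | 4-{(S)-hydroxy[(3R,4R)-4-(4-hydroxy-3,5-dimethoxybenzyl)oxolan-3-yl]methyl}-2,6-dimethoxyphenol | COc1cc(C[C@H]2COC[C@@H]2[C@H](O)c2cc(OC)c(O)c(OC)c2)cc(OC)c1O | target

Total step count: 10. Longest linear sequence: 9 steps (steps 1, 2, 3, 5, 6, 7, 8, 9, 10 from methyl syringate); step 4 is a one-step branch.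

Steps most likely to fail

Step 8. The palladium/O2 system may oxidise the free primary hydroxyl in competition with cyclopropanol opening. The transient exocyclic enone may also shift its double bond into conjugation with C4 and erode that stereocentre, or rest as its cyclic hemiketal because the 5-endo closure is slow. The fallback sets out from 12 and returns at 14 by separating oxidation from ring closure. The primary hydroxyl of 12 is silylated selectively (TBSCl, imidazole, CH2Cl2, 0 °C) to the tert-butyldimethylsilyl ether F1. F1 is opened with Pd(OAc)2 and O2 in DMSO to the isolated silyloxy enone F2. Fluoride (n-Bu4NF, THF, −20 °C) then releases the alkoxide, which should close onto the methylene under kinetic conditions and equilibrate to trans ketone 14.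

Step 7. Olefin exchange on titanium may be slow for the allylically branched alkene, so that direct addition of the Grignard reagent to the electron-rich aryl ester, or its reduction, takes over. The fallback sets out from 2 and 11 and returns at 12 by making the cyclopropanation intramolecular. Ester 2 is saponified (LiOH, THF–H2O) to 4-(benzyloxy)-3,5-dimethoxybenzoic acid F3. F3 is coupled with 11 (DCC, DMAP, CH2Cl2) to give the homoallyl aroate F4. Treatment of F4 with Ti(OiPr)4 and i-PrMgCl (Et2O, −50 to 20 °C) should generate the tethered titanacyclopropane, which undergoes intramolecular acyl substitution to diol 12.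

Step 9. Facial selectivity at the aryl ketone may be poor if the branched C3 substituent erodes reagent control or if the substrate bias opposes the catalyst. The fallback sets out from 14 and returns at 15 by correcting the centre after reduction. Ketone 14 is reduced to whichever epimer forms cleanly; if this is the (7R)-alcohol F5 (expected with the enantiomeric (S)-oxazaborolidine or LiBH(s-Bu)3 in a mismatched case), it is inverted by Mitsunobu esterification (4-nitrobenzoic acid, PPh3, DIAD, THF, 0 °C) to the (7S)-4-nitrobenzoate F6. Methanolysis (K2CO3, MeOH) then gives 15.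

Further compounds
F1 | step 8 | 2-[(2R)-1-[4-(benzyloxy)-3,5-dimethoxyphenyl]-3-{[tert-butyl(dimethyl)silyl]oxy}propan-2-yl]-1-[4-(benzyloxy)-3,5-dimethoxyphenyl]cyclopropan-1-ol | CC(C)(C)[Si](C)(C)OC[C@H](Cc1cc(OC)c(OCc2ccccc2)c(OC)c1)C1CC1(O)c1cc(OC)c(OCc2ccccc2)c(OC)c1
F2 | step 8 | (3R)-1-[4-(benzyloxy)-3,5-dimethoxyphenyl]-3-{[4-(benzyloxy)-3,5-dimethoxyphenyl]methyl}-4-{[tert-butyl(dimethyl)silyl]oxy}-2-methylidenebutan-1-one | CC(C)(C)[Si](C)(C)OC[C@H](Cc1cc(OC)c(OCc2ccccc2)c(OC)c1)C(=C)C(=O)c1cc(OC)c(OCc2ccccc2)c(OC)c1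
F3 | step 7 | 4-(benzyloxy)-3,5-dimethoxybenzoic acid | OC(=O)c1cc(OC)c(OCc2ccccc2)c(OC)c1
F4 | step 7 | (2R)-2-{[4-(benzyloxy)-3,5-dimethoxyphenyl]methyl}but-3-en-1-yl 4-(benzyloxy)-3,5-dimethoxybenzoate | C=C[C@@H](Cc1cc(OC)c(OCc2ccccc2)c(OC)c1)COC(=O)c1cc(OC)c(OCc2ccccc2)c(OC)c1
F5 | step 9 | (R)-[4-(benzyloxy)-3,5-dimethoxyphenyl][(3R,4R)-4-{[4-(benzyloxy)-3,5-dimethoxyphenyl]methyl}oxolan-3-yl]methanol | COc1cc(C[C@H]2COC[C@@H]2[C@@H](O)c2cc(OC)c(OCc3ccccc3)c(OC)c2)cc(OC)c1OCc1ccccc1
F6 | step 9 | (S)-[4-(benzyloxy)-3,5-dimethoxyphenyl][(3R,4R)-4-{[4-(benzyloxy)-3,5-dimethoxyphenyl]methyl}oxolan-3-yl]methyl 4-nitrobenzoate | COc1cc(C[C@H]2COC[C@@H]2[C@H](OC(=O)c2ccc(cc2)[N+](=O)[O-])c2cc(OC)c(OCc3ccccc3)c(OC)c2)cc(OC)c1OCc1ccccc1
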